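**Retrosynthetic overview**
- Target 13 ⇐ global debenzylation of open enone 12 ⇐ retro-oxa-Michael opening of the chromanone ring of tricycle 11.
- 11 ⇐ one flask: [4+1] annulation of an acyl o-quinone methide (from sulfone 5) with a chiral benzylic sulfur ylide (from 8), then CH2O/amine annulation of the neighbouring ArCH2C(=O)/ortho-OH pair.
- 5 ⇐ three-component union of phenol 2, arylglyoxal 4 and p-toluenesulfinic acid; 2 ⇐ catalogue deoxybenzoin 1; 4 ⇐ acetophenone 3.
- Ring order: all benzene rings are bought; the dihydrofuran ring (C2–C3 and C2–O bonds, both stereocentres) and the 3-arylchroman-4-one ring are made in the same operation; the chromanone ring masks the 2-arylacryloyl/phenol pair and is reopened in step 6.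

Assumption: deoxybenzoin 1 (the genistein precursor) is bought; it is otherwise one step from phloroglucinol and 4-hydroxyphenylacetic acid (BF3·OEt2).
Assumption: the ylide from sulfide 6 is taken to show the same facial sense as in its aldehyde epoxidations, which calls for the (1S,4S,5S)-sulfide (sold, or one step from (S)-limonene and sulfur); if a test run shows the opposite sense, its mirror image is used.

**Step 1**
Reactants: 1 2-(4-hydroxyphenyl)-1-(2,4,6-trihydroxyphenyl)ethan-1-one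
Product: 2 1-[4-(benzyloxy)-2,6-dihydroxyphenyl]-2-[4-(benzyloxy)phenyl]ethan-1-one
Conditions: BnBr (2.1 equiv), K2CO3, acetone, 40 °C
Reagents that add atoms: benzyl bromide, BrCc1ccccc1
Why: Williamson ether synthesis in which only the two phenols not hydrogen-bonded to the ketone are alkylated with 2 equiv of bromide, leaving both chelated ortho-OH groups free; no stereocentre.

**Step 2**
Reactants: 3 1-[2,4-bis(benzyloxy)phenyl]ethan-1-one
Product: 4 2-[2,4-bis(benzyloxy)phenyl]-2-oxoacetaldehyde (arylglyoxal, used as its hydrate)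
Conditions: SeO2, 1,4-dioxane–H2O (20:1), 95 °C
Reagents that add atoms: selenium dioxide, O=[Se]=O
Why: Riley oxidation of an aryl methyl ketone to the arylglyoxal, to which benzyl ethers are inert; no stereocentre.

**Step 3**
Reactants: 2 1-[4-(benzyloxy)-2,6-dihydroxyphenyl]-2-[4-(benzyloxy)phenyl]ethan-1-one (1.2 equiv); 4 2-[2,4-bis(benzyloxy)phenyl]-2-oxoacetaldehyde
Product: 5 1-[2,4-bis(benzyloxy)phenyl]-2-[6-(benzyloxy)-3-{[4-(benzyloxy)phenyl]acetyl}-2,4-dihydroxyphenyl]-2-(4-methylbenzenesulfonyl)ethan-1-one (racemic)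
Conditions: 4-MeC6H4SO2H (1.5 equiv), MgSO4, CH2Cl2, rt
Reagents that add atoms: p-toluenesulfinic acid, Cc1ccc(cc1)S(=O)O
Why: Three-component Friedel–Crafts hydroxyalkylation/sulfinate capture (the route to 2-(1-tosylalkyl)phenols): the glyoxal CHO is attacked by the ring position ortho to a free OH (the two such positions of 2 are equivalent) and the benzylic cation/o-quinone methide is trapped by sulfinate; the new stereocentre is racemic and is erased in step 5.

**Step 4**
Reactants: 6 (1S,4S,5S)-4,7,7-trimethyl-6-thiabicyclo[3.2.1]octane (isothiocineole); 7 1-(benzyloxy)-4-(bromomethyl)benzene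
Product: 8 (1S,4S,5S)-6-[4-(benzyloxy)benzyl]-4,7,7-trimethyl-6-thiabicyclo[3.2.1]octan-6-ium tetrafluoroborate
Conditions: NaBF4, CH2Cl2–H2O, rt
Reagents that add atoms: sodium tetrafluoroborate, [Na+].F[B-](F)(F)F
Why: S-Alkylation of the sulfide by the benzylic bromide with anion exchange (Aggarwal's sulfonium salt preparation), alkylation on the exposed sulfur lone pair giving one sulfonium diastereomer.

**Step 5 (key step)**
Reactants: 5 sulfone from step 3; 8 sulfonium salt from step 4 (1.3 equiv)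
Product: 11 (2R,3R)-4-(benzyloxy)-3-[2,4-bis(benzyloxy)benzoyl]-2,8-bis[4-(benzyloxy)phenyl]-2,3,7,8-tetrahydro-9H-furo[2,3-f]chromen-9-one, via o-quinone methide 9 (not isolated), via dihydrobenzofuran ketone 10 (not isolated)
Conditions: Cs2CO3 (3.5 equiv), MeCN–CH2Cl2, −20 → 0 °C; then (CH2O)n (1.5 equiv), Et2NH (0.3 equiv), 45 °C, same flask
Reagents that add atoms: formaldehyde (as paraformaldehyde), C=O
Why: Proposed new method: carbonate expels sulfinate from the phenoxide of 5 to give acyl o-quinone methide 9, the isothiocineole benzylic ylide adds through its single open face to the exocyclic carbon and the phenoxide displaces the sulfide with inversion (5-exo-tet), so the ylide carbon becomes C2 (R) while C3, alpha to the ketone, equilibrates to trans (R) to give 10, after which CH2O/Et2NH methylenates the ArCH2C(=O) group and the remaining chelated phenoxide closes on the enone (6-endo oxa-Michael), so the dihydrofuran and chromanone rings both form in this one operation; the closest known reactions are the [4+1] annulation of sulfur ylides with o-quinone methides, Aggarwal's isothiocineole ylide epoxidation and the formaldehyde/amine isoflavanone synthesis from 2-hydroxydeoxybenzoins.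

**Step 6**
Reactants: 11 furo-fused isoflavanone from step 5
Product: 12 1-{(2R,3R)-4-(benzyloxy)-3-[2,4-bis(benzyloxy)benzoyl]-2-[4-(benzyloxy)phenyl]-6-hydroxy-2,3-dihydro-1-benzofuran-7-yl}-2-[4-(benzyloxy)phenyl]prop-2-en-1-one
Conditions: MgBr2·OEt2 (3 equiv), Et3N (3 equiv), CH2Cl2, 0 °C → rt; cold aq. AcOH quench
Reagents that add atoms: none
Why: Proposed new method: Mg2+ binds the chromanone carbonyl, Et3N removes the alpha-aryl C–H (soft enolisation) and the enolate expels the ortho-acyl aryloxide (E1cB retro-oxa-Michael, retro-6-endo), the magnesium phenoxide–ketone chelate making the opening downhill and blocking re-addition until the acidic quench; the closest known reaction is the base-induced opening of flavanones to 2'-hydroxychalcones; C2 is untouched because opening of the dihydrofuran would be a disfavoured retro-5-endo process and the 4-benzyloxyphenyl group cannot form a p-quinone methide, and C3 re-equilibrates to trans.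

**Step 7**
Reactants: 12 open enone from step 6
Product: 13 1-[(2R,3R)-3-(2,4-dihydroxybenzoyl)-4,6-dihydroxy-2-(4-hydroxyphenyl)-2,3-dihydro-1-benzofuran-7-yl]-2-(4-hydroxyphenyl)prop-2-en-1-one (target)
Conditions: BCl3 (12 equiv), C6HMe5 (15 equiv), CH2Cl2, −78 → −40 °C; MeOH/H2O quench, no basic work-up; RP-HPLC (0.1% HCO2H)
Reagents that add atoms: none
Why: BCl3/pentamethylbenzene cleavage of aryl benzyl ethers (benzyl cations trapped by the arene) at low temperature, where the C6–O–BCl2 group chelates the enone carbonyl and cannot add to the methylene, and the acidic work-up leaves the hydrogen-bonded 2'-hydroxy-6'-alkoxy-type enone open; C2 and C3 keep their configuration (any reversible C2–O ionisation re-closes trans under control of C3).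

**Compound list**
1 | 2-(4-hydroxyphenyl)-1-(2,4,6-trihydroxyphenyl)ethan-1-one | O=C(Cc1ccc(O)cc1)c1c(O)cc(O)cc1O | starting material
2 | 1-[4-(benzyloxy)-2,6-dihydroxyphenyl]-2-[4-(benzyloxy)phenyl]ethan-1-one | O=C(Cc1ccc(OCc2ccccc2)cc1)c1c(O)cc(OCc2ccccc2)cc1O | intermediate
3 | 1-[2,4-bis(benzyloxy)phenyl]ethan-1-one | CC(=O)c1ccc(OCc2ccccc2)cc1OCc1ccccc1 | starting material
4 | 2-[2,4-bis(benzyloxy)phenyl]-2-oxoacetaldehyde | O=CC(=O)c1ccc(OCc2ccccc2)cc1OCc1ccccc1 | intermediate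
5 | 1-[2,4-bis(benzyloxy)phenyl]-2-[6-(benzyloxy)-3-{[4-(benzyloxy)phenyl]acetyl}-2,4-dihydroxyphenyl]-2-(4-methylbenzenesulfonyl)ethan-1-one (racemic) | Cc1ccc(cc1)S(=O)(=O)C(C(=O)c1ccc(OCc2ccccc2)cc1OCc1ccccc1)c1c(O)c(C(=O)Cc2ccc(OCc3ccccc3)cc2)c(O)cc1OCc1ccccc1 | intermediate
6 | (1S,4S,5S)-4,7,7-trimethyl-6-thiabicyclo[3.2.1]octane (isothiocineole) | C[C@H]1CC[C@H]2C[C@@H]1SC2(C)C | starting material
7 | 1-(benzyloxy)-4-(bromomethyl)benzene | BrCc1ccc(OCc2ccccc2)cc1 | starting material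
8 | (1S,4S,5S)-6-[4-(benzyloxy)benzyl]-4,7,7-trimethyl-6-thiabicyclo[3.2.1]octan-6-ium tetrafluoroborate | C[C@H]1CC[C@H]2C[C@@H]1[S+](Cc1ccc(OCc3ccccc3)cc1)C2(C)C.F[B-](F)(F)F | intermediate
9 | 6-{2-[2,4-bis(benzyloxy)phenyl]-2-oxoethylidene}-5-(benzyloxy)-2-{[4-(benzyloxy)phenyl]acetyl}-3-hydroxycyclohexa-2,4-dien-1-one (o-quinone methide) | O=C1C(C(=O)Cc2ccc(OCc3ccccc3)cc2)=C(O)C=C(OCc2ccccc2)C1=CC(=O)c1ccc(OCc2ccccc2)cc1OCc1ccccc1 | intermediate (not isolated)
10 | 1-{(2R,3R)-4-(benzyloxy)-3-[2,4-bis(benzyloxy)benzoyl]-2-[4-(benzyloxy)phenyl]-6-hydroxy-2,3-dihydro-1-benzofuran-7-yl}-2-[4-(benzyloxy)phenyl]ethan-1-one | O=C(Cc1ccc(OCc2ccccc2)cc1)c1c(O)cc(OCc2ccccc2)c2c1O[C@@H](c1ccc(OCc3ccccc3)cc1)[C@@H]2C(=O)c1ccc(OCc2ccccc2)cc1OCc1ccccc1 | intermediate (not isolated)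
11 | (2R,3R)-4-(benzyloxy)-3-[2,4-bis(benzyloxy)benzoyl]-2,8-bis[4-(benzyloxy)phenyl]-2,3,7,8-tetrahydro-9H-furo[2,3-f]chromen-9-one (10 with its 6-O and 7-acyl group tied as O–CH2–CH(Ar)–C(=O); both epimers at the new CH) | O=C1C(c2ccc(OCc3ccccc3)cc2)COc2cc(OCc3ccccc3)c3c(O[C@@H](c4ccc(OCc5ccccc5)cc4)[C@@H]3C(=O)c3ccc(OCc4ccccc4)cc3OCc3ccccc3)c21 | intermediate
12 | 1-{(2R,3R)-4-(benzyloxy)-3-[2,4-bis(benzyloxy)benzoyl]-2-[4-(benzyloxy)phenyl]-6-hydroxy-2,3-dihydro-1-benzofuran-7-yl}-2-[4-(benzyloxy)phenyl]prop-2-en-1-one | C=C(C(=O)c1c(O)cc(OCc2ccccc2)c2c1O[C@@H](c1ccc(OCc3ccccc3)cc1)[C@@H]2C(=O)c1ccc(OCc2ccccc2)cc1OCc1ccccc1)c1ccc(OCc2ccccc2)cc1 | intermediate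
13 | 1-[(2R,3R)-3-(2,4-dihydroxybenzoyl)-4,6-dihydroxy-2-(4-hydroxyphenyl)-2,3-dihydro-1-benzofuran-7-yl]-2-(4-hydroxyphenyl)prop-2-en-1-one | C=C(C(=O)c1c(O)cc(O)c2c1O[C@@H](c1ccc(O)cc1)[C@@H]2C(=O)c1ccc(O)cc1O)c1ccc(O)cc1 | target

**Step count and risks**
Total steps: 7. Longest linear sequence: 5 (1 → 2 → 5 → 11 → 12 → 13).

Steps most likely to fail:

- **Step 5** (untested asymmetric ylide annulation on an acyl o-quinone methide, followed by the formaldehyde stage in the same flask). Fallback, setting out from 2 and 3 and coming back at 11: aldol condensation of 3 with 4-(benzyloxy)benzaldehyde (KOH, EtOH) gives (E)-1-[2,4-bis(benzyloxy)phenyl]-3-[4-(benzyloxy)phenyl]prop-2-en-1-one F1. A Mn(OAc)3/Cu(OAc)2 oxidative radical [3+2] annulation of phenol 2 with F1 (AcOH, 60 °C) gives trans-10 as the racemate, that is 10 together with its (2S,3S)-enantiomer F2. Preparative chiral SFC removes F2, and 10 is taken through the (CH2O)n/Et2NH stage of step 5 to 11.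

- **Step 6** (ring opening may stall, or the enone may re-add or oligomerise). Fallback, setting out from 10 and coming back at 13: step 5 is stopped before the formaldehyde stage and 10 is isolated. BnBr/K2CO3/DMF (60 °C) caps the last phenol to give 1-{(2R,3R)-4,6-bis(benzyloxy)-3-[2,4-bis(benzyloxy)benzoyl]-2-[4-(benzyloxy)phenyl]-2,3-dihydro-1-benzofuran-7-yl}-2-[4-(benzyloxy)phenyl]ethan-1-one F3. Mannich methylenation ((CH2O)n, i-Pr2NH·TFA, THF, 65 °C) gives the corresponding 2-arylprop-2-en-1-one F4, which cannot cyclise. BCl3/C6HMe5 as in step 7 then gives 13.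

- **Step 7** (BCl3 may add HCl to the enone or ionise the benzylic C2–O bond). Fallback, setting out from 11 and coming back at 13: H2, Pd/C (EtOAc–THF) removes the benzyl groups while the enone is still masked in the chromanone ring, giving (2R,3R)-3-(2,4-dihydroxybenzoyl)-4-hydroxy-2,8-bis(4-hydroxyphenyl)-2,3,7,8-tetrahydro-9H-furo[2,3-f]chromen-9-one F5. Ac2O/NaOAc (90 °C) acetylates the phenols and opens the chromanone in the manner of the flavanone → chalcone acetate reaction, giving the open hexaacetate of 13, F6. NH4OAc in aqueous MeOH (rt) removes the acetates without base and gives 13.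

**Further compounds**
F1 | step 5 | (E)-1-[2,4-bis(benzyloxy)phenyl]-3-[4-(benzyloxy)phenyl]prop-2-en-1-one | O=C(/C=C/c1ccc(OCc2ccccc2)cc1)c1ccc(OCc2ccccc2)cc1OCc1ccccc1
F2 | step 5 | (2S,3S)-enantiomer of 10 | O=C(Cc1ccc(OCc2ccccc2)cc1)c1c(O)cc(OCc2ccccc2)c2c1O[C@H](c1ccc(OCc3ccccc3)cc1)[C@H]2C(=O)c1ccc(OCc2ccccc2)cc1OCc1ccccc1
F3 | step 6 | 1-{(2R,3R)-4,6-bis(benzyloxy)-3-[2,4-bis(benzyloxy)benzoyl]-2-[4-(benzyloxy)phenyl]-2,3-dihydro-1-benzofuran-7-yl}-2-[4-(benzyloxy)phenyl]ethan-1-one | O=C(Cc1ccc(OCc2ccccc2)cc1)c1c(OCc2ccccc2)cc(OCc2ccccc2)c2c1O[C@@H](c1ccc(OCc3ccccc3)cc1)[C@@H]2C(=O)c1ccc(OCc2ccccc2)cc1OCc1ccccc1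
F4 | step 6 | 1-{(2R,3R)-4,6-bis(benzyloxy)-3-[2,4-bis(benzyloxy)benzoyl]-2-[4-(benzyloxy)phenyl]-2,3-dihydro-1-benzofuran-7-yl}-2-[4-(benzyloxy)phenyl]prop-2-en-1-one | C=C(C(=O)c1c(OCc2ccccc2)cc(OCc2ccccc2)c2c1O[C@@H](c1ccc(OCc3ccccc3)cc1)[C@@H]2C(=O)c1ccc(OCc2ccccc2)cc1OCc1ccccc1)c1ccc(OCc2ccccc2)cc1
F5 | step 7 | (2R,3R)-3-(2,4-dihydroxybenzoyl)-4-hydroxy-2,8-bis(4-hydroxyphenyl)-2,3,7,8-tetrahydro-9H-furo[2,3-f]chromen-9-one | O=C1C(c2ccc(O)cc2)COc2cc(O)c3c(O[C@@H](c4ccc(O)cc4)[C@@H]3C(=O)c3ccc(O)cc3O)c21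
F6 | step 7 | hexaacetate of 13 | C=C(C(=O)c1c(OC(C)=O)cc(OC(C)=O)c2c1O[C@@H](c1ccc(OC(C)=O)cc1)[C@@H]2C(=O)c1ccc(OC(C)=O)cc1OC(C)=O)c1ccc(OC(C)=O)cc1
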